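Amounts come first here: whatever Z, E and G hold came out of the L charged, so the share you are asked for is [Z] divided by the L that has gone.

    L ⇌ Z (K1 = 0.63, k1 = 2.4 × 10⁻⁴ s⁻¹)
    Z ⇌ E (K2 = 0.48, k2 = 2.5 × 10⁻⁴ s⁻¹)
    E ⇌ L (k3 = 5.2 × 10⁻⁵ s⁻¹)
    Z → G (k4 = 2.7 × 10⁻⁴ s⁻¹)

| setting | spring | midnight | summer |
|---|---|---|---|
| L | 11 mM | 11 mM | 11 mM |
| time | 1.0 h |  |  |
| remark | a closed flask charged with all of it at once and left for 1.0 h | a single well-mixed tank run continuously and read at steady state, 3.00 h in it on average | one stirred flow tank at steady state, fed with the mixture as stated, mean residence time 1.0 h |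

* order of the set-ups by the share of Z in all that became Z or E or G, at the outlet or at the end, highest first (spring / midnight / summer)
* share of Z in all that became Z or E or G, at the outlet or at the end, spring
* share of Z in all that became Z or E or G, at the outlet or at the end, midnight
* share of Z in all that became Z or E or G, at the outlet or at the end, summer

Each reverse constant is the forward one divided by its equilibrium constant. So Z goes back to L at 1.37 h⁻¹, on to E at 0.900 h⁻¹ and on to G at 0.972 h⁻¹, while E returns to Z at 1.88 h⁻¹ and to L at 0.187 h⁻¹. L feeds E directly at 0.0566 h⁻¹, far less than it feeds Z at 0.864 h⁻¹, so I leave that path out.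

In spring, the closed flask, Z and E empty with half-lives of 0.214 h and 0.336 h, both shorter than 1.0 h, so they can follow L. Divide the rate at which E is made by the rate at which it is unmade, and time drops out: [E]/[Z] is 0.436. Do the same for Z, counting as lost what E does not hand back, and you get the standing ratio, [Z]/[L] with making and unmaking of Z in balance, a quasi-steady-state ratio of 0.356.

L, Z and E then form one pool holding 1.51 parts per part of L, and it leaks to G at 0.229 h⁻¹. Taking the pool as spread from the start, I reckon spring's L at 52.6 % of the charge, and so a share of 39.5 %.

In a tank, G leaves as fast as it is made, so [G]/[Z] is the constant to G times the mean residence time. Borrow the closed flask's 0.436 for [E]/[Z] as an estimate, and the share comes to about 41.5 % in summer and about 23.0 % in midnight, so I expect midnight to stand last. Spring at 39.5 % and summer at 41.5 % stand too near for so rough a reckoning, and I leave those two unranked.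

The forecast says spring > summer > midnight, with 45.5 %, 22.9 % and 42.7 %, higher than my spring figure, and for the tanks its way was to “solve the linear steady-state balances”.

The simulation gives spring > summer > midnight, at 45.5 %, 22.9 % and 42.7 %. In spring 55.8 % of the L remains, more than my 52.6 %. Put that L into the standing ratio and the share comes to 44.9 %, so the gap in my figure sits in the amount of L. Reading spring at 0.819 h or 1.22 h moves the share by 5 points.

Read the same flask at 2.5 h: the pool gives L at 37.3 % and a share of 21.2 %. The computed flask holds 34.7 % of L and a share of 23.3 %.

All constants belong to no real substance; what happens was integrated by code.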